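The last dawn reading, 10.0 % at 10.0 h, was half the first, and that ratio raised my question: what would this flask hold at 15 h, and which remedy would pay?

all flasks: substrate 0.10 M
- dawn: catalyst 0.12 mol%; temperature 25 °C; the very flask that is asked about, followed so far
- summer: catalyst 0.18 mol%; temperature 10 °C; run made earlier
- flask: catalyst 0.12 mol%; temperature 25 °C; time 15 h

| dawn: time / h | dawn: target / % | summer: time / h | summer: target / % |
|---|---|---|---|
| 0.667 | 19.3 | 0.500 | 12.9 |
| 1.50 | 17.4 | 1.33 | 25.6 |
| 4.00 | 11.8 | 3.00 | 30.2 |
| 10.0 | 10.0 | 4.00 | 30.2 |

(each reading ± 0.5 percentage points)

- west: change nothing and wait 15 h more
- south-west: at 15 h add catalyst, 50.0 % of the amount charged, then wait 15 h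
- south-east: at 15 h raise the temperature by 20 K, then wait 15 h
- north-west: at 15 h take out 90 % of the target then present, then wait 15 h

- removed target is counted in
- what was read earlier has a scatter of 0.5 percentage points, one standard deviation
- additions bring no volume worth counting

- target, in percent of the substrate first charged, at 15 h
- the remedy with the largest gain of target, or "none" below 2 percentage points (west / south-west / south-east / north-west / none)
- target present, with what was taken out counted in, in percent of the substrate first charged, after south-west
- target present, with what was taken out counted in, in percent of the substrate first charged, after south-east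

Was the target still moving? In the dawn run, the hourly fall from 4.00 h to 10.0 h was smaller by a factor of 7.47 than the fall just before it. So I read the curve as nearly level and committed to about 10.0 % at 15 h, a reading with a scatter of 0.5 percentage points.

What did the level mean? I wrote the balance of the substrate charged: target plus everything else makes the whole, so 90.0 % of the charge stood unread. The dawn readings could not separate a balance from a stopped catalyst. I bet on a balance, the thermodynamic end of a kinetic overshoot (kinetic against thermodynamic control), and so expected no gain from waiting or from more catalyst.

What would a take-out bring? If the pool left in the dawn flask returns to the same level share, the gain is the share taken out, times the level share, times one minus the level share. This take-out gain came to 8.1 points, more than the margin of 2 points. I chose north-west.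

The forecast gave 9.9 % at 15 h, north-west as best, 9.8 % after south-west and 4 % after south-east. Its ground for the first two remedies was “Waiting or adding catalyst changes nothing.”

    substrate + catalyst ⇌ target + catalyst, rate k1*[substrate]*[catalyst] forward; the back reaction follows from the equilibrium constant (K = 0.530, k = 110 M⁻¹ min⁻¹, Ea = 56.0 kJ mol⁻¹, ΔH = −17.0 kJ mol⁻¹)
    target ⇌ isomer of the product (K = 8.20, k = 0.0220 min⁻¹, Ea = 90.0 kJ mol⁻¹, ΔH = −5.00 kJ mol⁻¹)
    (constants at 25 °C)

The flask held 9.05 % at 15 h, and north-west gained 7.4 points, while south-west left 9.02 % and south-east 8.99 %. At 15.0 h the isomer of the product held 73.8 % and substrate 17.1 %. My take-out gain of 8.1 points, reckoned again with 9.05 % as the level share, came to 7.4 points. For the repeat kept at 10 °C, which held 17.2 % at 15 h and was not shown level, the same product came to 13 points.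

The numbers in the tables were generated by integration for an exercise; noise was put on by code.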